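(The numbers in the tables were generated by integration for an exercise; scatter was added.)

Two of us disagree about this flask.

| flask | substrate | catalyst | remark | time |
|---|---|---|---|---|
| gamma | 0.050 M | 49 µM | the very flask that is asked about, followed so far |  |
| eta | 0.10 M | 49 µM | run made earlier |  |
| flask | 0.050 M | 49 µM |  | 40 min |

| run | time / min | isomer of the product / % | target / % |
|---|---|---|---|
| gamma | 0.417 | 43 | 28 |
| gamma | 0.833 | 51 | 21 |
| gamma | 1.33 | 55 | 21 |
| gamma | 2.50 | 53 | 22 |
| gamma | 5.00 | 50 | 23 |
| gamma | 8.00 | 51 | 19 |
| gamma | 15.0 | 48 | 18 |
| eta | 0.417 | 44 | 29 |
| eta | 0.833 | 51 | 24 |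
| eta | 2.00 | 56 | 18 |
| eta | 4.00 | 55 | 18 |
| eta | 8.00 | 47 | 19 |
| eta | 15.0 | 42 | 17 |
| eta | 30.0 | 34 | 17 |

(readings scatter by 2 percentage points)

1. the best time, 40 min at the latest, for isomer of the product
2. the amount of isomer of the product, in percent of the substrate charged, at that time

One of us argues for thermodynamic control: the isomer of the product reaches equilibrium with target and substrate, the gamma run's slide of 7 percentage points joins two readings that each scatter by 2 points, and so a late time should serve as well as an early one. The other turns to the eta run, at twice the charge, where isomer plus target, S, goes from 74.0% at 2.00 min to 51.0% at 30.0 min. Since self-condensation takes two substrates, she expects a second-order loss, S falling from its starting value S₀ as S₀/(1 + κt), where κ, the drain constant, is the rise of S₀/S per minute and grows in proportion to the charge. The eta run reads 0.0161 min⁻¹, so this flask, at its lower charge, gets κ = 0.008053 min⁻¹. The first gamma reading, taken as a pseudo-first-order approach to 55%, gives a rise time τ of 0.274 min. The rise's tail then meets the drain at t = τ ln(1/κτ) = 1.68 min, and she commits to that time, to a height near 54.0%, the mean of the two gamma readings on either side of it, and, letting the isomer keep its share of S from the reading at 1.33 min, to 41.9% by 40 min.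

The forecast, “The maximum falls where the rise's tail equals the slow decay”, says 54% at 2 min; the flask gives 53.9% at 1.76 min.

    substrate ⇌ target (K = 0.900, k = 0.140 s⁻¹)
    target + catalyst ⇌ isomer of the product + catalyst, rate k2*[catalyst]*[target] forward; the back reaction follows from the equilibrium constant (K = 2.60, k = 6.80 M⁻¹ s⁻¹)
    isomer of the product + catalyst ⇌ substrate + catalyst, rate k3*[catalyst]*[isomer of the product] forward; the back reaction follows from the equilibrium constant (k = 560 M⁻¹ s⁻¹)
    2 substrate → self-condensation product (k = 0.0240 M⁻¹ s⁻¹)

At 40.0 min this flask holds 41.6% of the isomer, level with the drain reckoning, and 24.7% as self-condensation product, so in this flask the late time does not serve as well as the early one. The equilibrium view keeps the first minutes: this flask still holds 53.1% at 4.00 min, 0.8 points below its best, against readings scattering by 2 points. The equation of the drain step holds no catalyst, so I carry κ unchanged to the neighbouring flask with 1.2 × 10⁻⁴ M of catalyst: its peak of 54.5%, with the drain counted from the start, reckons to 41.2% at 40 min, and that flask holds 41.7%.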